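**Retrosynthetic overview**
- The strategy rests on the C4 carbonyl of the pyridone ring, which is bonded to C4a of the benzo ring on one side and to C3 on the other, so C4 can be brought in as carbon monoxide.
- Cutting C4a–C4, C4–C3 and N1–C2 gives three components: 2-iodo-N-methylaniline (benzo ring, N1 and its methyl), carbon monoxide (C4=O) and 1-hexadecyne (C3, C2 and the tetradecyl chain).
- 2-Iodo-N-methylaniline comes from 2-iodoaniline by reductive N-monomethylation; the methyl group is placed before the annulation, which avoids N- versus O-alkylation of a 4-quinolone.
- Ring order: the benzo ring is bought, and the pyridone ring is the only ring formed, in the last step.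

Key step: step 2

Remark: the target has no stereocentre, so no stereocontrol is needed; the route has two steps, so two steps are ranked by risk at the end.

**Step 1**
Reactants: 1 2-iodoaniline
Product: 3 2-iodo-N-methylaniline, via N-(methoxymethyl)-2-iodoaniline 2 (not isolated)
Conditions: (CH2O)n (1.5 equiv), NaOMe (5 equiv), MeOH, 65 °C; then NaBH4 (2 equiv), 65 °C
Reagents that add atoms: paraformaldehyde (formaldehyde), C=O
Why: This is a reductive N-methylation (reductive amination) in which formaldehyde condenses with the aniline in methanolic NaOMe to the N-methoxymethyl aniline 2, a mask of the N-methylene imine that NaBH4 reduces to the N-methyl group, and since the secondary amine 3 cannot form a neutral imine under these basic conditions a second methylation should be shut off while the C–I bond is left alone by borohydride.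

**Step 2**
Reactants: 3 2-iodo-N-methylaniline; 4 1-hexadecyne (1.5 equiv); 5 carbon monoxide
Product: 8 1-methyl-2-tetradecylquinolin-4(1H)-one, via aryl ynone 6 (not isolated), via diethylamino enone 7 (not isolated)
Conditions: PdCl2(PPh3)2 (5 mol %), CO (20 bar), Et2NH, 120 °C, autoclave, copper-free
Reagents that add atoms: none
Why: PdCl2(PPh3)2 is reduced in the amine to zerovalent palladium, which inserts into the C–I bond of 3; CO insertion gives the aroylpalladium iodide, and amine-assisted alkynylation by 4 followed by reductive elimination releases ynone 6 (bonds C4a–C4 and C4–C3). Diethylamine adds to the β-carbon of 6 to give enaminone 7, and the ortho N-methylamino group displaces diethylamine at that same carbon by addition–elimination (bond N1–C2), so the pyridone ring closes in a 6-endo-trig mode on 7, which is equivalent to the 6-endo-dig aza-Michael closure of 6. The closest known reaction type is the palladium-catalysed carbonylative Sonogashira coupling–cyclization of 2-iodoanilines with terminal alkynes in a secondary amine to give 2-substituted 4-quinolones. No stereocentre is formed. The step needs CO insertion to outrun direct alkynylation (which would lead to a 2-alkynylaniline and then an indole), which copper-free conditions and 20 bar CO should secure, and it needs nitrogen to attack the β-carbon and not the α-carbon (5-exo), which the polarisation of the ynone by its carbonyl and the diethylamino leaving group on C2 should secure; the aromatic vinylogous amide of 8 should make the closure irreversible.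

**Compound list**
1 | 2-iodoaniline | Nc1ccccc1I | starting material
2 | N-(methoxymethyl)-2-iodoaniline | COCNc1ccccc1I | intermediate (not isolated)
3 | 2-iodo-N-methylaniline | CNc1ccccc1I | intermediate
4 | 1-hexadecyne | CCCCCCCCCCCCCCC#C | starting material
5 | carbon monoxide | [C-]#[O+] | starting material
6 | 1-[2-(methylamino)phenyl]heptadec-2-yn-1-one | CCCCCCCCCCCCCCC#CC(=O)c1ccccc1NC | intermediate (not isolated)
7 | (E)-3-(diethylamino)-1-[2-(methylamino)phenyl]heptadec-2-en-1-one | CCCCCCCCCCCCCC/C(N(CC)CC)=C\C(=O)c1ccccc1NC | intermediate (not isolated)
8 | 1-methyl-2-tetradecylquinolin-4(1H)-one | CCCCCCCCCCCCCCc1cc(=O)c2ccccc2n1C | target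

**Total step count:** 2
**Longest linear sequence:** 2 steps (1 → 3 → 8)

**Steps most likely to fail** (the route has only two steps; both are ranked, the riskier first)

1. Step 2. The aroylpalladium intermediate may be captured by diethylamine (aminocarbonylation to a benzamide). Alkynylation may also run ahead of CO insertion and end in indole formation, or the amine exchange at the hindered N-methylamino group may stall at the enaminone stage. The fallback builds the pyridone ring without palladium or carbon monoxide and sets out from 4. Markovnikov hydration of 4 (catalytic Ph3PAuCl and AgOTf, aqueous methanol, 60 °C) should give 2-hexadecanone F1. Kinetic deprotonation at the methyl group with lithium diisopropylamide (LiN(i-Pr)2, THF, −78 °C, enolate in about twofold excess) should give lithium hexadec-1-en-2-olate F2. This enolate is acylated at the C4 carbonyl of purchased N-methylisatoic anhydride F3 in a Claisen-type reaction, with ring opening and loss of carbon dioxide, to give 1-[2-(methylamino)phenyl]heptadecane-1,3-dione F4. On warming and mildly acidic work-up the N-methylamino group of F4 condenses with the alkyl ketone, and the fallback returns to the route at 8.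

2. Step 1. The weakly nucleophilic ortho-iodoaniline may convert incompletely to the methoxymethyl adduct, or may condense twice with formaldehyde to an aminal, so that the reduction returns starting aniline or a mixture. The fallback replaces the one-pot reductive alkylation by acylation and reduction and sets out from 1. N-Formylation with acetic formic anhydride (HCO2H and Ac2O, THF, 0 °C to room temperature) should give N-(2-iodophenyl)formamide F5. Reduction of the formamide with BH3·SMe2 in THF at reflux, followed by a methanol quench, should return to the route at 3; monoalkylation is fixed by the single formyl group and the aryl iodide is inert to borane.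

**Further compounds**
F1 | step 2 | 2-hexadecanone | CCCCCCCCCCCCCCC(C)=O
F2 | step 2 | lithium hexadec-1-en-2-olate | [Li+].[O-]C(=C)CCCCCCCCCCCCCC
F3 | step 2 | N-methylisatoic anhydride (purchased) | CN1C(=O)OC(=O)c2ccccc21
F4 | step 2 | 1-[2-(methylamino)phenyl]heptadecane-1,3-dione | CCCCCCCCCCCCCCC(=O)CC(=O)c1ccccc1NC
F5 | step 1 | N-(2-iodophenyl)formamide | O=CNc1ccccc1I
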